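The cycloheptene ring is disconnected across its only olefin, C5=C6 (azulene numbering), the trisubstituted double bond flanked by the acyloxy carbon C4 and the C7–C8 ethano bridge. Ring-closing metathesis of a cyclopentane-based diene closes this seven-membered ring last, fixes the olefin position unambiguously and locks the trans ring fusion in one operation. The precursor is a pentasubstituted cyclopentanol bearing a 1-hydroxyallyl arm and, trans to it on the neighbouring quaternary carbon, a 3-methylbut-3-enyl arm. It arises in three steps from 3-ethoxycyclopentenone through copper-catalysed asymmetric conjugate methylation with in-flask anti-aldol capture by acrolein and isopropylcerium addition; acylation and deacetylation finish.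

Key step: step 4

Remark: the chiral N-heterocyclic carbene ligand of step 2 is taken as the enantiomer that gives the (3S)-configured quaternary carbon; the mirror-image ligand would be used if the sense of induction proved opposite.

Step 1
Reactants: 1 3-ethoxycyclopent-2-en-1-one; 2 4-bromo-2-methylbut-1-ene
Product: 5 3-(3-methylbut-3-en-1-yl)cyclopent-2-en-1-one, via Grignard reagent 3 (not isolated), via magnesium alkoxide 4 (not isolated)
Conditions: 2, Mg, THF, 25–40 °C; then 1, THF, 0 °C; then 1 M aq. HCl, 25 °C
Reagents that add atoms: none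
Why: Stork–Danheiser transposition, in which the Grignard reagent adds 1,2 to the vinylogous ester and acid hydrolysis of the enol ether with loss of ethanol moves the carbonyl to give the 3-alkylcyclopentenone, no stereocentre being formed.

Step 2
Reactants: 5 3-(3-methylbut-3-en-1-yl)cyclopent-2-en-1-one; 6 acrolein
Product: 8 (2S,3S)-2-[(1S)-1-hydroxyprop-2-en-1-yl]-3-methyl-3-(3-methylbut-3-en-1-yl)cyclopentan-1-one, via aluminium enolate 7 (not isolated)
Conditions: Me3Al (3 equiv), Cu(OTf)2 (5 mol %), chiral sulfonate-bearing N-heterocyclic carbene ligand (6 mol %, from its imidazolinium salt), THF, −78 °C; then acrolein (5 equiv), −78 °C; aq. potassium sodium tartrate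
Reagents that add atoms: trimethylaluminium, C[Al](C)C
Why: Copper-catalysed asymmetric conjugate addition of Me3Al to the β-substituted cyclopentenone should set the quaternary carbon (3S) under ligand control, and the regiodefined aluminium enolate 7 should then add to acrolein in a tandem conjugate addition–aldol reaction through a Zimmerman–Traxler chair (ring-locked E-enolate, hence the anti aldol that fixes C2 against the carbinol carbon) on the enolate face opposite the longer 3-methylbutenyl arm, which places the new side chain cis to methyl.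

Step 3
Reactants: 8 (2S,3S)-2-[(1S)-1-hydroxyprop-2-en-1-yl]-3-methyl-3-(3-methylbut-3-en-1-yl)cyclopentan-1-one
Product: 9 (1R,2S,3S)-2-[(1S)-1-hydroxyprop-2-en-1-yl]-3-methyl-3-(3-methylbut-3-en-1-yl)-1-(propan-2-yl)cyclopentan-1-ol
Conditions: iPrMgCl (4 equiv), CeCl3 (4 equiv), THF, −78 to −40 °C; aq. NH4Cl
Reagents that add atoms: isopropylmagnesium chloride, CC(C)[Mg]Cl
Why: Organocerium 1,2-addition to the ketone should suppress enolisation, β-hydride reduction and retro-aldol cleavage, and isopropyl should enter the carbonyl face opposite the adjacent C2 side chain, which sets C1 as R with the tertiary hydroxyl cis to that side chain.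

Step 4
Reactants: 9 (1R,2S,3S)-2-[(1S)-1-hydroxyprop-2-en-1-yl]-3-methyl-3-(3-methylbut-3-en-1-yl)-1-(propan-2-yl)cyclopentan-1-ol
Product: 10 (3R,3aS,4S,8aS)-6,8a-dimethyl-3-(propan-2-yl)-1,2,3,3a,4,7,8,8a-octahydroazulene-3,4-diol
Conditions: second-generation Grubbs catalyst (5 mol %), CH2Cl2 (0.005 M), 40 °C
Reagents that add atoms: none
Why: Ruthenium-alkylidene olefin metathesis, in which the catalyst loads on the monosubstituted vinyl group of the allylic carbinol, the new alkylidene undergoes [2+2] cycloaddition with the tethered 1,1-disubstituted olefin, and cycloreversion releases ethylene and the cyclic trisubstituted alkene. The closest known reaction type is ring-closing metathesis of a vinyl carbinol with an isopropenyl-type olefin to a trisubstituted cycloheptene, a well-established closure for hydroazulene terpenoids. The seven-membered ring closes by formation of the C5=C6 double bond between the two side-chain termini, the ring size enforcing the cis ring olefin. No new stereocentre arises; the trans ring fusion follows from C2 and C3 of 9, whose two arms are trans on the cyclopentane and can only meet in the trans-fused bicycle. The step needs cyclisation to outrun intermolecular metathesis and allylic-alcohol isomerisation, which high dilution, the non-dimerising 1,1-disubstituted partner and the accelerating free allylic hydroxyl should secure, and since these two olefins are the only ones in 9 the double bond cannot end up elsewhere.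

Step 5
Reactants: 10 (3R,3aS,4S,8aS)-6,8a-dimethyl-3-(propan-2-yl)-1,2,3,3a,4,7,8,8a-octahydroazulene-3,4-diol; 11 4-(acetyloxy)benzoyl chloride
Product: 12 (3R,3aS,4S,8aS)-3-hydroxy-6,8a-dimethyl-3-(propan-2-yl)-1,2,3,3a,4,7,8,8a-octahydroazulen-4-yl 4-(acetyloxy)benzoate
Conditions: 11 (1.5 equiv), Et3N, DMAP (0.2 equiv), CH2Cl2, 0 to 25 °C
Reagents that add atoms: none
Why: DMAP-catalysed acylation (nucleophilic catalysis) should be selective for the secondary allylic hydroxyl because the tertiary hydroxyl between isopropyl and the ring fusion is too hindered, and the carbinol configuration is retained since its C–O bond is untouched.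

Step 6
Reactants: 12 (3R,3aS,4S,8aS)-3-hydroxy-6,8a-dimethyl-3-(propan-2-yl)-1,2,3,3a,4,7,8,8a-octahydroazulen-4-yl 4-(acetyloxy)benzoate
Product: 13 (3R,3aS,4S,8aS)-3-hydroxy-6,8a-dimethyl-3-(propan-2-yl)-1,2,3,3a,4,7,8,8a-octahydroazulen-4-yl 4-hydroxybenzoate
Conditions: K2CO3 (0.2 equiv), MeOH, 0 °C
Reagents that add atoms: none
Why: Base-catalysed transesterification (methanolysis) should cleave only the aryl acetate, a phenyl ester far more electrophilic than the hindered secondary alkyl benzoate, whose carbonyl is further deactivated once the para-phenoxide forms.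

Compound list
1 | 3-ethoxycyclopent-2-en-1-one | CCOC1=CC(=O)CC1 | starting material
2 | 4-bromo-2-methylbut-1-ene | CC(=C)CCBr | starting material
3 | bromo(3-methylbut-3-en-1-yl)magnesium | CC(=C)CC[Mg]Br | intermediate
4 | bromomagnesium 3-ethoxy-1-(3-methylbut-3-en-1-yl)cyclopent-2-en-1-olate | CCOC1=CC(O[Mg]Br)(CCC(C)=C)CC1 | intermediate
5 | 3-(3-methylbut-3-en-1-yl)cyclopent-2-en-1-one | CC(=C)CCC1=CC(=O)CC1 | intermediate
6 | acrolein (prop-2-enal) | C=CC=O | starting material
7 | dimethyl{[(3S)-3-methyl-3-(3-methylbut-3-en-1-yl)cyclopent-1-en-1-yl]oxy}alumane | C1=C(O[Al](C)C)CC[C@]1(C)CCC(C)=C | intermediate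
8 | (2S,3S)-2-[(1S)-1-hydroxyprop-2-en-1-yl]-3-methyl-3-(3-methylbut-3-en-1-yl)cyclopentan-1-one | C=C[C@H](O)[C@@H]1[C@@](C)(CCC(C)=C)CCC1=O | intermediate
9 | (1R,2S,3S)-2-[(1S)-1-hydroxyprop-2-en-1-yl]-3-methyl-3-(3-methylbut-3-en-1-yl)-1-(propan-2-yl)cyclopentan-1-ol | C=C[C@H](O)[C@@H]1[C@@](C)(CCC(C)=C)CC[C@@]1(O)C(C)C | intermediate
10 | (3R,3aS,4S,8aS)-6,8a-dimethyl-3-(propan-2-yl)-1,2,3,3a,4,7,8,8a-octahydroazulene-3,4-diol | CC1=C[C@H](O)[C@@H]2[C@@](C)(CC1)CC[C@@]2(O)C(C)C | intermediate
11 | 4-(acetyloxy)benzoyl chloride | CC(=O)Oc1ccc(cc1)C(Cl)=O | starting material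
12 | (3R,3aS,4S,8aS)-3-hydroxy-6,8a-dimethyl-3-(propan-2-yl)-1,2,3,3a,4,7,8,8a-octahydroazulen-4-yl 4-(acetyloxy)benzoate | CC1=C[C@H](OC(=O)c2ccc(OC(C)=O)cc2)[C@@H]2[C@@](C)(CC1)CC[C@@]2(O)C(C)C | intermediate
13 | (3R,3aS,4S,8aS)-3-hydroxy-6,8a-dimethyl-3-(propan-2-yl)-1,2,3,3a,4,7,8,8a-octahydroazulen-4-yl 4-hydroxybenzoate | CC1=C[C@H](OC(=O)c2ccc(O)cc2)[C@@H]2[C@@](C)(CC1)CC[C@@]2(O)C(C)C | target

Total step count: 6. Longest linear sequence: 6 steps.

Steps most likely to fail

Step 2. Residual Me3Al may consume acrolein before the aluminium enolate is captured. Facial discrimination at the enolate carbon between the methyl and the 3-methylbutenyl substituent of the adjacent quaternary centre may be low, which would erode the trans relationship needed for the ring fusion. Ligand control may also be incomplete for this enone. The fallback sets out from 5. The same conjugate methylation is run but quenched with TMSOTf, so that the trimethylsilyl enol ether F1 can be isolated free of aluminium and copper. MeLi in THF at 0 °C then regenerates the enolate as the lithium enolate F2, and acrolein is added at −78 °C for a closed-chair lithium aldol. This returns to the route at 8, with the two bond formations uncoupled and the counter-ion open to tuning.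

Step 3. The metal aldolate may fragment by retro-aldol reaction, enolisation or β-hydride reduction may compete with addition to the hindered ketone, and alkoxide-directed delivery may send isopropyl to the wrong face. The fallback sets out from 8. The secondary hydroxyl is silylated (TESCl, imidazole, DMF) to the triethylsilyl ether F3. iPrMgCl/CeCl3 in THF at −78 °C then gives the silylated tertiary alcohol F4; the bulky, non-chelating silyloxy arm should leave only the opposite carbonyl face open. TBAF/AcOH in THF removes silicon and returns to the route at 9.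

Step 4. Intermolecular metathesis may give oligomers, ruthenium hydride species may isomerise the allylic alcohol to an ethyl ketone, and the 1,3-diol may sequester the catalyst. The fallback sets out from 9. The secondary hydroxyl is acylated first with 11 (Et3N, DMAP, CH2Cl2) to the diene ester F5. The ring is then closed on this allylic ester with the second-generation Hoveyda–Grubbs catalyst in toluene at 80 °C; the ester cannot tautomerise to a ketone and does not chelate ruthenium. This returns to the route directly at 12.

Further compounds
F1 | step 2 | trimethyl{[(3S)-3-methyl-3-(3-methylbut-3-en-1-yl)cyclopent-1-en-1-yl]oxy}silane | C1=C(O[Si](C)(C)C)CC[C@]1(C)CCC(C)=C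
F2 | step 2 | lithium (3S)-3-methyl-3-(3-methylbut-3-en-1-yl)cyclopent-1-en-1-olate | C1=C(O[Li])CC[C@]1(C)CCC(C)=C
F3 | step 3 | (2S,3S)-3-methyl-3-(3-methylbut-3-en-1-yl)-2-[(1S)-1-(triethylsilyloxy)prop-2-en-1-yl]cyclopentan-1-one | C=C[C@H](O[Si](CC)(CC)CC)[C@@H]1[C@@](C)(CCC(C)=C)CCC1=O
F4 | step 3 | (1R,2S,3S)-3-methyl-3-(3-methylbut-3-en-1-yl)-1-(propan-2-yl)-2-[(1S)-1-(triethylsilyloxy)prop-2-en-1-yl]cyclopentan-1-ol | C=C[C@H](O[Si](CC)(CC)CC)[C@@H]1[C@@](C)(CCC(C)=C)CC[C@@]1(O)C(C)C
F5 | step 4 | (1S)-1-[(1S,2R,5S)-2-hydroxy-5-methyl-5-(3-methylbut-3-en-1-yl)-2-(propan-2-yl)cyclopentyl]prop-2-en-1-yl 4-(acetyloxy)benzoate | C=C[C@H](OC(=O)c1ccc(OC(C)=O)cc1)[C@@H]1[C@@](C)(CCC(C)=C)CC[C@@]1(O)C(C)C
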